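**Plan**
- Retrosynthesis: cut O7–C1 and C2–Br of the oxabicycle together (bromoetherification of a 4-methylcyclohex-3-en-1-ol), then C3–C4 (intramolecular Reformatsky aldol), then C4–C5 (ester enolate plus Weinreb amide), then C4'–Br of the cyclohexyl ring.
- Enabling feature: in the carbocycle C1–C6 of the 7-oxabicyclo[2.2.1]heptane, bridgehead C1 (methyl, O7, C2, C6) is the carbinol carbon of (R)-linalool. Its vinyl group is C2–C3 and becomes a bromomethyl ketone, so an enolate can exist only at C3 and closes onto the C4 ketone.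
- Forward: the bromocyclohexane ring is completed first and the chain is joined at C4–C5. Ring C1–C6 closes in step 15; the oxygen bridge is closed (step 17), opened (step 19) and closed again together with C2–Br (step 20).
- Stereochemistry: C4' comes from a CBS reduction and is inverted by bromide; C1' is locked cis by a bicyclic lactone. C1 comes from linalool, is relayed to C4 by the first ether closure, and C1/C2 are re-set from C4 by anti bromoetherification.

Key step: step 15

Remark: commercial (R)-(−)-linalool is assumed to be of high enantiomeric purity; C1–C6/O7 are the oxabicycle locants of 27 and primed locants belong to its bromocyclohexyl ring.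

**Step 1**
Reactants: 1 diethyl 4-oxocyclohexane-1,1-dicarboxylate
Product: 2 diethyl 3,3-dimethyl-4-oxocyclohexane-1,1-dicarboxylate
Conditions: KOtBu (2.3 equiv), MeI (3 equiv), THF, 0 °C → rt
Reagents that add atoms: iodomethane, CI
Why: Ketone α,α-dimethylation under equilibrating alkoxide conditions: the monomethyl ketone should re-enolise mainly toward the substituted carbon and alkylate again, so the geminal product is expected to predominate (the 3,5-isomer is removed by chromatography), and the malonate carbon has no acidic hydrogen.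

**Step 2**
Reactants: 2 diethyl 3,3-dimethyl-4-oxocyclohexane-1,1-dicarboxylate
Product: 3 diethyl (4R)-4-hydroxy-3,3-dimethylcyclohexane-1,1-dicarboxylate
Conditions: (S)-Me-CBS (0.1 equiv), BH3·SMe2 (0.7 equiv), THF, −20 °C; MeOH quench
Reagents that add atoms: none
Why: Corey–Bakshi–Shibata reduction of an achiral ketone flanked by CMe2 (large) and CH2 (small): the (S)-catalyst should give the (R)-carbinol, and because C1 carries two identical esters there is no matched/mismatched problem; the esters survive at this temperature.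

**Step 3**
Reactants: 3 diethyl (4R)-4-hydroxy-3,3-dimethylcyclohexane-1,1-dicarboxylate
Product: 4 ethyl (4R)-4-hydroxy-3,3-dimethylcyclohexane-1-carboxylate (C1 epimers)
Conditions: LiCl, H2O, DMSO, 155 °C
Reagents that add atoms: none
Why: Krapcho dealkoxycarbonylation of a geminal diester; C1 forms as a mixture of epimers that step 4 is designed to converge.

**Step 4**
Reactants: 4 ethyl (4R)-4-hydroxy-3,3-dimethylcyclohexane-1-carboxylate (C1 epimers)
Product: 5 (1R,4S)-6,6-dimethyl-2-oxabicyclo[2.2.2]octan-3-one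
Conditions: KOtBu (0.2 equiv), toluene, 110 °C, EtOH distilled off
Reagents that add atoms: none
Why: Base-mediated ester epimerisation coupled to lactonisation (transesterification): only the epimer with the ester cis to the alkoxide can close the bridged lactone, so both epimers should drain into one lactone whose bridgehead (former C1) is set by the CBS-derived carbinol and can no longer enolise.

**Step 5**
Reactants: 5 (1R,4S)-6,6-dimethyl-2-oxabicyclo[2.2.2]octan-3-one
Product: 6 (1S,4R)-4-hydroxy-N-methoxy-N,3,3-trimethylcyclohexane-1-carboxamide (cis)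
Conditions: MeNH(OMe)·HCl, AlMe3, CH2Cl2, 0 °C → rt; Rochelle salt
Reagents that add atoms: N,O-dimethylhydroxylamine hydrochloride, CNOC.Cl
Why: Weinreb aminolysis of a lactone by the aluminium amide: acyl–oxygen cleavage touches neither stereocentre and gives the cis hydroxy amide (amide equatorial, hydroxyl axial).

**Step 6**
Reactants: 6 (1S,4R)-4-hydroxy-N-methoxy-N,3,3-trimethylcyclohexane-1-carboxamide
Product: 7 (1S,4S)-4-bromo-N-methoxy-N,3,3-trimethylcyclohexane-1-carboxamide (trans)
Conditions: CBr4, PPh3, toluene, 0 → 50 °C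
Reagents that add atoms: tetrabromomethane, BrC(Br)(Br)Br
Why: Appel reaction with inversion: the axial alkoxyphosphonium group is displaced by bromide along the equatorial trajectory, as known for axial cyclohexanols next to a gem-dimethyl carbon, which should give the diequatorial trans bromide with the (4S) centre.

**Step 7**
Reactants: 8 (R)-(−)-linalool
Product: 9 triethyl{[(3R)-3,7-dimethylocta-1,6-dien-3-yl]oxy}silane
Conditions: TESOTf, 2,6-lutidine, CH2Cl2, −78 → 0 °C
Reagents that add atoms: triethylsilyl trifluoromethanesulfonate, CC[Si](CC)(CC)OS(=O)(=O)C(F)(F)F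
Why: Silylation of a tertiary allylic alcohol with a silyl triflate and a hindered base; the carbinol centre is not involved.

**Step 8**
Reactants: 9 triethyl{[(3R)-3,7-dimethylocta-1,6-dien-3-yl]oxy}silane
Product: 11 (4R)-4-methyl-4-(triethylsilyloxy)hex-5-enoic acid, via aldehyde 10 (not isolated)
Conditions: O3 (1 equiv, Sudan Red 7B endpoint), CH2Cl2, −78 °C; PPh3; then NaClO2, NaH2PO4, 2-methyl-2-butene, t-BuOH/H2O, rt
Reagents that add atoms: ozone, [O-][O+]=O; sodium chlorite, [Na+].[O-]Cl=O
Why: Ozonolysis is selective for the electron-rich trisubstituted alkene over the vinyl group when ozone is metered against a dye, and the aldehyde is oxidised in the same flask by a Pinnick oxidation that leaves the vinyl group and silyl ether alone.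

**Step 9**
Reactants: 11 (4R)-4-methyl-4-(triethylsilyloxy)hex-5-enoic acid
Product: 12 prop-2-enyl (4R)-4-methyl-4-(triethylsilyloxy)hex-5-enoate
Conditions: allyl bromide, K2CO3, DMF, rt
Reagents that add atoms: allyl bromide, C=CCBr
Why: Carboxylate O-alkylation (SN2); the allyl ester is chosen because it can later be removed under neutral conditions.

**Step 10**
Reactants: 12 prop-2-enyl (4R)-4-methyl-4-(triethylsilyloxy)hex-5-enoate; 7 (1S,4S)-4-bromo-N-methoxy-N,3,3-trimethylcyclohexane-1-carboxamide
Product: 14 prop-2-enyl (4R)-2-[(1S,4S)-4-bromo-3,3-dimethylcyclohexane-1-carbonyl]-4-methyl-4-(triethylsilyloxy)hex-5-enoate (C2 epimers), via lithium enolate 13 (not isolated)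
Conditions: LDA (1.05 equiv per 12), THF, −78 °C; then 7 (0.8 equiv), −78 → −10 °C; aq. NH4Cl
Reagents that add atoms: lithium diisopropylamide, CC(C)N([Li])C(C)C (lithium in 13 only)
Why: Crossed Claisen-type acylation of an ester enolate by a Weinreb amide: the chelated tetrahedral adduct persists until work-up, so no excess base is present to epimerise C1' or attack the hindered equatorial bromide; this forms C4–C5, and the new α-centre disappears in step 11.

**Step 11**
Reactants: 14 prop-2-enyl (4R)-2-[(1S,4S)-4-bromo-3,3-dimethylcyclohexane-1-carbonyl]-4-methyl-4-(triethylsilyloxy)hex-5-enoate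
Product: 16 (4R)-1-[(1S,4S)-4-bromo-3,3-dimethylcyclohexyl]-4-methyl-4-(triethylsilyloxy)hex-5-en-1-one, via β-keto acid 15 (not isolated)
Conditions: Pd(PPh3)4 (5 mol%), morpholine (2 equiv), THF, rt
Reagents that add atoms: none
Why: Tsuji–Trost-type deallylation (allyl transfer to morpholine) frees the β-keto acid, which decarboxylates at room temperature; the neutral conditions should preserve the silyl ether, the secondary bromide and C1'.

**Step 12**
Reactants: 16 (4R)-1-[(1S,4S)-4-bromo-3,3-dimethylcyclohexyl]-4-methyl-4-(triethylsilyloxy)hex-5-en-1-one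
Product: 17 (4R)-1-[(1S,4S)-4-bromo-3,3-dimethylcyclohexyl]-4-(oxiran-2-yl)-4-(triethylsilyloxy)pentan-1-one (oxirane epimers)
Conditions: Oxone, CF3COCH3, NaHCO3, aq. Na2EDTA, MeCN, 0 °C
Reagents that add atoms: potassium peroxymonosulfate (Oxone), [K+].[O-]S(=O)(=O)OO
Why: Epoxidation of a monosubstituted alkene by methyl(trifluoromethyl)dioxirane generated in situ; dioxiranes do not attack the ketone, silyl ether or alkyl bromide, and the epoxide epimers converge later.

**Step 13**
Reactants: 17 (4R)-1-[(1S,4S)-4-bromo-3,3-dimethylcyclohexyl]-4-(oxiran-2-yl)-4-(triethylsilyloxy)pentan-1-one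
Product: 18 (4R)-6-bromo-1-[(1S,4S)-4-bromo-3,3-dimethylcyclohexyl]-5-hydroxy-4-methyl-4-(triethylsilyloxy)hexan-1-one (C5 epimers)
Conditions: LiBr, AcOH, THF, rt
Reagents that add atoms: lithium bromide, [Li+].[Br-]
Why: Regioselective SN2 opening of a terminal epoxide by bromide at the unhindered CH2 (bromohydrin formation); the weak acid should leave the tertiary silyl ether in place.

**Step 14**
Reactants: 18 (4R)-6-bromo-1-[(1S,4S)-4-bromo-3,3-dimethylcyclohexyl]-5-hydroxy-4-methyl-4-(triethylsilyloxy)hexan-1-one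
Product: 19 (3R)-1-bromo-6-[(1S,4S)-4-bromo-3,3-dimethylcyclohexyl]-3-methyl-3-(triethylsilyloxy)hexane-2,6-dione
Conditions: Dess–Martin periodinane, NaHCO3, CH2Cl2, 0 °C → rt
Reagents that add atoms: none
Why: Dess–Martin oxidation of a secondary bromohydrin to the α-bromo ketone under buffered, non-basic conditions that avoid epoxide re-closure and silyl migration.

**Step 15**
Reactants: 19 (3R)-1-bromo-6-[(1S,4S)-4-bromo-3,3-dimethylcyclohexyl]-3-methyl-3-(triethylsilyloxy)hexane-2,6-dione
Product: 21 (2R)-5-[(1S,4S)-4-bromo-3,3-dimethylcyclohexyl]-5-hydroxy-2-methyl-2-(triethylsilyloxy)cyclohexan-1-one (C5 epimers), via samarium enolate 20 (not isolated)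
Conditions: SmI2 (2.2 equiv), THF, −78 °C; sat. NH4Cl
Reagents that add atoms: samarium(II) iodide, I[Sm]I (samarium and iodine in 20 only)
Why: Two single-electron transfers cleave the primary C–Br bond and give the samarium(III) enolate 20 only at C3, which adds to the C4 ketone and forms C3–C4. The closest known reaction type is the samarium(II)- or zinc-mediated intramolecular Reformatsky-type aldol cyclisation of α-halo ketones onto ketones. The carbocycle C1–C6 closes in a 6-(enolendo)-exo-trig mode. The new C4 carbinol (C5 of 21) is controlled by no element of the substrate and is expected as a mixture, which is acceptable because C4 is ionised in step 17. The step needs chemoselectivity for the α-bromo ketone over the secondary bromide, the C4 ketone and the α-silyloxy group, and an enolate at C3 only. The first follows from the much faster reduction of α-halo ketones at −78 °C, the second from C1 being quaternary, and the base-free medium keeps C1' (α to the other ketone) intact.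

**Step 16**
Reactants: 21 (2R)-5-[(1S,4S)-4-bromo-3,3-dimethylcyclohexyl]-5-hydroxy-2-methyl-2-(triethylsilyloxy)cyclohexan-1-one
Product: 22 (4R)-1-[(1S,4S)-4-bromo-3,3-dimethylcyclohexyl]-4-methyl-4-(triethylsilyloxy)cyclohexane-1,3-diol (C1 and C3 epimers)
Conditions: NaBH4, CeCl3·7H2O, MeOH, −40 → 0 °C
Reagents that add atoms: none
Why: Luche reduction at low temperature, which should outpace retro-aldol cleavage; the new carbinol configuration does not matter because this carbon is re-oxidised in step 18.

**Step 17**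
Reactants: 22 (4R)-1-[(1S,4S)-4-bromo-3,3-dimethylcyclohexyl]-4-methyl-4-(triethylsilyloxy)cyclohexane-1,3-diol
Product: 23 (1R,4S)-4-[(1S,4S)-4-bromo-3,3-dimethylcyclohexyl]-1-methyl-7-oxabicyclo[2.2.1]heptan-2-ol (C2 epimers)
Conditions: TsOH·H2O (0.3 equiv), CH2Cl2, 0 °C → rt
Reagents that add atoms: none
Why: Acid-catalysed cyclodehydration of a 1,4-diol derivative (1,4-cineole-type SN1 etherification): the tertiary C4 carbinol ionises (C1 is shielded by its β-hydroxyl and silyl ether) and the C1 oxygen, held on one face by the linalool centre, captures the cation across the ring with loss of the silyl group, so both C4 epimers should converge on the (1R,4S) bridge.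

**Step 18**
Reactants: 23 (1R,4S)-4-[(1S,4S)-4-bromo-3,3-dimethylcyclohexyl]-1-methyl-7-oxabicyclo[2.2.1]heptan-2-ol
Product: 24 (1R,4S)-4-[(1S,4S)-4-bromo-3,3-dimethylcyclohexyl]-1-methyl-7-oxabicyclo[2.2.1]heptan-2-one
Conditions: Dess–Martin periodinane, NaHCO3, CH2Cl2, rt
Reagents that add atoms: none
Why: Dess–Martin oxidation of a secondary alcohol; both C2 epimers give the same ketone, which as a strained β-alkoxy ketone is kept away from base until step 19.

**Step 19**
Reactants: 24 (1R,4S)-4-[(1S,4S)-4-bromo-3,3-dimethylcyclohexyl]-1-methyl-7-oxabicyclo[2.2.1]heptan-2-one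
Product: 26 (1S)-1-[(1S,4S)-4-bromo-3,3-dimethylcyclohexyl]-4-methylcyclohex-3-en-1-ol, via hydrazone 25 (not isolated)
Conditions: N2H4·H2O (10 equiv), AcOH (cat.), EtOH, 80 °C; then KOtBu (cat.), DMSO, rt
Reagents that add atoms: hydrazine hydrate, NN.O (nitrogen in 25 only)
Why: Kishner–Leonard eliminative reduction (the α-alkoxy counterpart of the Wharton reaction): the deprotonated hydrazone expels the strained C1–O7 bond and the alkenyl diazene loses N2 to leave the C1=C2 alkene, while the oxygen stays on C4 with the configuration fixed in step 17.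

**Step 20**
Reactants: 26 (1S)-1-[(1S,4S)-4-bromo-3,3-dimethylcyclohexyl]-4-methylcyclohex-3-en-1-ol
Product: 27 (1R,2R,4S)-2-bromo-4-[(1S,4S)-4-bromo-3,3-dimethylcyclohexyl]-1-methyl-7-oxabicyclo[2.2.1]heptane (target)
Conditions: NBS (1.1 equiv), CH2Cl2, 0 °C, dark
Reagents that add atoms: N-bromosuccinimide, O=C1CCC(=O)N1Br
Why: Bromoetherification (halocyclisation) of a 4-methylcyclohex-3-enol: only the bromonium ion on the face opposite the axial C4 hydroxyl can be captured, oxygen adds to the tertiary C1 (Markovnikov) and bromine ends anti to it, which should re-form the (1R,4S) bridge and set the endo (2R) bromide.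

**Compound list**
1 | diethyl 4-oxocyclohexane-1,1-dicarboxylate | CCOC(=O)C1(CCC(=O)CC1)C(=O)OCC | starting material
2 | diethyl 3,3-dimethyl-4-oxocyclohexane-1,1-dicarboxylate | CCOC(=O)C1(CCC(=O)C(C)(C)C1)C(=O)OCC | intermediate
3 | diethyl (4R)-4-hydroxy-3,3-dimethylcyclohexane-1,1-dicarboxylate | CCOC(=O)C1(CC[C@@H](O)C(C)(C)C1)C(=O)OCC | intermediate
4 | ethyl (4R)-4-hydroxy-3,3-dimethylcyclohexane-1-carboxylate (C1 epimers) | CCOC(=O)C1CC[C@@H](O)C(C)(C)C1 | intermediate
5 | (1R,4S)-6,6-dimethyl-2-oxabicyclo[2.2.2]octan-3-one | O=C1O[C@@H]2CC[C@H]1CC2(C)C | intermediate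
6 | (1S,4R)-4-hydroxy-N-methoxy-N,3,3-trimethylcyclohexane-1-carboxamide | CON(C)C(=O)[C@H]1CC[C@@H](O)C(C)(C)C1 | intermediate
7 | (1S,4S)-4-bromo-N-methoxy-N,3,3-trimethylcyclohexane-1-carboxamide | CON(C)C(=O)[C@H]1CC[C@H](Br)C(C)(C)C1 | intermediate
8 | (R)-(−)-linalool | CC(C)=CCC[C@@](C)(O)C=C | starting material
9 | triethyl{[(3R)-3,7-dimethylocta-1,6-dien-3-yl]oxy}silane | CC(C)=CCC[C@@](C)(O[Si](CC)(CC)CC)C=C | intermediate
10 | (4R)-4-methyl-4-(triethylsilyloxy)hex-5-enal | O=CCC[C@@](C)(O[Si](CC)(CC)CC)C=C | intermediate (not isolated)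
11 | (4R)-4-methyl-4-(triethylsilyloxy)hex-5-enoic acid | OC(=O)CC[C@@](C)(O[Si](CC)(CC)CC)C=C | intermediate
12 | prop-2-enyl (4R)-4-methyl-4-(triethylsilyloxy)hex-5-enoate | C=CCOC(=O)CC[C@@](C)(O[Si](CC)(CC)CC)C=C | intermediate
13 | lithium enolate of 12 | [Li]OC(OCC=C)=CC[C@@](C)(O[Si](CC)(CC)CC)C=C | intermediate (not isolated)
14 | prop-2-enyl (4R)-2-[(1S,4S)-4-bromo-3,3-dimethylcyclohexane-1-carbonyl]-4-methyl-4-(triethylsilyloxy)hex-5-enoate (C2 epimers) | C=CCOC(=O)C(C[C@@](C)(O[Si](CC)(CC)CC)C=C)C(=O)[C@H]1CC[C@H](Br)C(C)(C)C1 | intermediate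
15 | (4R)-2-[(1S,4S)-4-bromo-3,3-dimethylcyclohexane-1-carbonyl]-4-methyl-4-(triethylsilyloxy)hex-5-enoic acid (C2 epimers) | OC(=O)C(C[C@@](C)(O[Si](CC)(CC)CC)C=C)C(=O)[C@H]1CC[C@H](Br)C(C)(C)C1 | intermediate (not isolated)
16 | (4R)-1-[(1S,4S)-4-bromo-3,3-dimethylcyclohexyl]-4-methyl-4-(triethylsilyloxy)hex-5-en-1-one | O=C(CC[C@@](C)(O[Si](CC)(CC)CC)C=C)[C@H]1CC[C@H](Br)C(C)(C)C1 | intermediate
17 | (4R)-1-[(1S,4S)-4-bromo-3,3-dimethylcyclohexyl]-4-(oxiran-2-yl)-4-(triethylsilyloxy)pentan-1-one (oxirane epimers) | O=C(CC[C@@](C)(O[Si](CC)(CC)CC)C2CO2)[C@H]1CC[C@H](Br)C(C)(C)C1 | intermediate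
18 | (4R)-6-bromo-1-[(1S,4S)-4-bromo-3,3-dimethylcyclohexyl]-5-hydroxy-4-methyl-4-(triethylsilyloxy)hexan-1-one (C5 epimers) | O=C(CC[C@@](C)(O[Si](CC)(CC)CC)C(O)CBr)[C@H]1CC[C@H](Br)C(C)(C)C1 | intermediate
19 | (3R)-1-bromo-6-[(1S,4S)-4-bromo-3,3-dimethylcyclohexyl]-3-methyl-3-(triethylsilyloxy)hexane-2,6-dione | CC1(C)C[C@@H](C(=O)CC[C@@](C)(O[Si](CC)(CC)CC)C(=O)CBr)CC[C@@H]1Br | intermediate (key-step precursor)
20 | diiodosamarium(III) enolate of 19 | O=C(CC[C@@](C)(O[Si](CC)(CC)CC)C(=C)O[Sm](I)I)[C@H]1CC[C@H](Br)C(C)(C)C1 | intermediate (not isolated)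
21 | (2R)-5-[(1S,4S)-4-bromo-3,3-dimethylcyclohexyl]-5-hydroxy-2-methyl-2-(triethylsilyloxy)cyclohexan-1-one (C5 epimers) | CC1(C)C[C@@H](C2(O)CC[C@@](C)(O[Si](CC)(CC)CC)C(=O)C2)CC[C@@H]1Br | intermediate (key-step product)
22 | (4R)-1-[(1S,4S)-4-bromo-3,3-dimethylcyclohexyl]-4-methyl-4-(triethylsilyloxy)cyclohexane-1,3-diol (C1 and C3 epimers) | CC1(C)C[C@@H](C2(O)CC[C@@](C)(O[Si](CC)(CC)CC)C(O)C2)CC[C@@H]1Br | intermediate
23 | (1R,4S)-4-[(1S,4S)-4-bromo-3,3-dimethylcyclohexyl]-1-methyl-7-oxabicyclo[2.2.1]heptan-2-ol (C2 epimers) | CC1(C)C[C@@H]([C@@]23CC[C@@](C)(O2)C(O)C3)CC[C@@H]1Br | intermediate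
24 | (1R,4S)-4-[(1S,4S)-4-bromo-3,3-dimethylcyclohexyl]-1-methyl-7-oxabicyclo[2.2.1]heptan-2-one | CC1(C)C[C@@H]([C@@]23CC[C@@](C)(O2)C(=O)C3)CC[C@@H]1Br | intermediate
25 | hydrazone of 24 | CC1(C)C[C@@H]([C@@]23CC[C@@](C)(O2)C(=NN)C3)CC[C@@H]1Br | intermediate (not isolated)
26 | (1S)-1-[(1S,4S)-4-bromo-3,3-dimethylcyclohexyl]-4-methylcyclohex-3-en-1-ol | CC1(C)C[C@@H]([C@]2(O)CCC(C)=CC2)CC[C@@H]1Br | intermediate
27 | (1R,2R,4S)-2-bromo-4-[(1S,4S)-4-bromo-3,3-dimethylcyclohexyl]-1-methyl-7-oxabicyclo[2.2.1]heptane | CC1(C)C[C@@H]([C@@]23CC[C@@](C)(O2)[C@H](Br)C3)CC[C@@H]1Br | target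

**Totals**
Total step count: 20. Longest linear sequence: 17 steps (steps 1–6, then 10–20); the linalool branch (steps 7–9) joins at step 10.

**Steps most likely to fail**

Step 17. The C4 cation may lose a proton or take a 1,2-hydride shift from C1' before the C1 oxygen arrives, which would give dienes or erode the configuration of the ring-junction methine. Fallback, from 21 back to 23, with no free carbocation: 21 is dehydrated by mesylation and E1cB elimination (MsCl, Et3N, then DBU) to the conjugated enone (6R)-3-[(1S,4S)-4-bromo-3,3-dimethylcyclohexyl]-6-methyl-6-(triethylsilyloxy)cyclohex-2-en-1-one F1. Luche reduction gives the allylic alcohol F2, and TBAF frees the tertiary hydroxyl to give the diol F3. Intramolecular oxymercuration with Hg(OCOCF3)2 delivers the C1 oxygen to C4 and gives the organomercurial F4, and NaBH4/NaOH demercuration gives 23.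

Step 19. Hydrazone formation at the neopentyl ketone may be slow, plain Wolff–Kishner reduction may occur without opening of the bridge, or base may remove HBr from ring B. Fallback, from 24 directly to 27, keeping the bridge intact: 24 is converted with (PhO)3P·Br2/Et3N into the C2=C3 vinyl bromide 2-bromo-4-[(1S,4S)-4-bromo-3,3-dimethylcyclohexyl]-1-methyl-7-oxabicyclo[2.2.1]hept-2-ene F5. Diimide (from 2-nitrobenzenesulfonylhydrazide, Et3N) should then add hydrogen to the strained alkene from the exo face, the side of the oxygen bridge, which leaves bromine endo and gives 27.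

Step 15. The enolate may be protonated (simple debromination to the methyl ketone), the tertiary samarium aldolate may revert by retro-aldol cleavage, or excess reductant may cleave the α-silyloxy group. Fallback, from 19 to 21, with a preformed enol ether and Lewis acid instead of a metal enolate: reductive silylation with Zn/TMSCl gives the regiodefined trimethylsilyl enol ether of 19, F6. This is closed onto the C4 ketone by an intramolecular Mukaiyama aldol addition (BF3·OEt2 or TiCl4, CH2Cl2, −78 °C) to give 21.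

**Further compounds**
F1 | step 17 | (6R)-3-[(1S,4S)-4-bromo-3,3-dimethylcyclohexyl]-6-methyl-6-(triethylsilyloxy)cyclohex-2-en-1-one | CC1(C)C[C@@H](C2=CC(=O)[C@](C)(O[Si](CC)(CC)CC)CC2)CC[C@@H]1Br
F2 | step 17 | (6R)-3-[(1S,4S)-4-bromo-3,3-dimethylcyclohexyl]-6-methyl-6-(triethylsilyloxy)cyclohex-2-en-1-ol (C1 epimers) | CC1(C)C[C@@H](C2=CC(O)[C@](C)(O[Si](CC)(CC)CC)CC2)CC[C@@H]1Br
F3 | step 17 | (1R)-4-[(1S,4S)-4-bromo-3,3-dimethylcyclohexyl]-1-methylcyclohex-3-ene-1,2-diol (C2 epimers) | CC1(C)C[C@@H](C2=CC(O)[C@](C)(O)CC2)CC[C@@H]1Br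
F4 | step 17 | 3-(trifluoroacetoxymercurio) derivative of 23 | CC1(C)C[C@@H]([C@@]23CC[C@@](C)(O2)C(O)C3[Hg]OC(=O)C(F)(F)F)CC[C@@H]1Br
F5 | step 19 | 2-bromo-4-[(1S,4S)-4-bromo-3,3-dimethylcyclohexyl]-1-methyl-7-oxabicyclo[2.2.1]hept-2-ene (bridgeheads as in 24) | CC1(C)C[C@@H]([C@@]23CC[C@@](C)(O2)C(Br)=C3)CC[C@@H]1Br
F6 | step 15 | trimethylsilyl enol ether of 19 (enol ether at the former bromomethyl ketone) | O=C(CC[C@@](C)(O[Si](CC)(CC)CC)C(=C)O[Si](C)(C)C)[C@H]1CC[C@H](Br)C(C)(C)C1
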